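**Retrosynthetic overview**
- The target comes from its hexabenzyl ether by hydrogenolysis. The ether comes from a (2R)-3-acyloxy-2H-chromene by face-selective hydrogenation of the enol-ester bond C3=C4, so C2 relays its configuration to C3.
- Ring C is the only ring built, and it is made in one operation from 3,5-bis(benzyloxy)phenol (ring A) and an α-acyloxy enal that already carries C4–C3–C2, ring B and the benzoate. Ortho-hydroxyalkylation forms C4–C4a. Oxa-6π closure of a vinylogous o-quinone methide under a chiral Brønsted acid forms O1–C2.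
- Enabling feature: ring A is a phloroglucinol ring. C4a lies ortho to O1 and to the C5 oxygen and para to the C7 oxygen, so C4a and O1 form a 1,3-C,O-bis-nucleophile that can be dearomatised for a moment. C4 and C2 are the 1,3-termini of the bridge, C2 is benzylic to electron-rich ring B, and the C3 ester can be carried as an enol ester one oxidation level up.
- The enal comes from a propargylic 4-(benzyloxy)benzoate by gold-catalysed 1,2-acyloxy shift and oxidation. That ester comes from tribenzylated gallaldehyde, an ethynyl Grignard reagent and the acyl chloride.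

Key step: step 4

Assumption: the sense of induction of the chiral acid in step 4 cannot be deduced from a close model, so the catalyst enantiomer that favours the (2R)-chromene is chosen by trial.
Assumption: 3,4,5-trihydroxybenzaldehyde, 4-(benzyloxy)benzoyl chloride and 3,5-bis(benzyloxy)phenol are taken as catalogue compounds.

Step 1
Reactants: 1 3,4,5-trihydroxybenzaldehyde
Product: 2 3,4,5-tris(benzyloxy)benzaldehyde
Conditions: BnBr (3.5 equiv), K2CO3, DMF, 60 °C
Reagents that add atoms: benzyl bromide, BrCc1ccccc1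
Why: Williamson ether synthesis in which the three phenoxides are alkylated by SN2 while the aldehyde is inert to carbonate, and benzyl is chosen because all six benzyl groups of the route fall together in the last step.

Step 2
Reactants: 2 3,4,5-tris(benzyloxy)benzaldehyde; 3 4-(benzyloxy)benzoyl chloride
Product: 5 rac-1-[3,4,5-tris(benzyloxy)phenyl]prop-2-yn-1-yl 4-(benzyloxy)benzoate, via bromomagnesium propargylic alkoxide 4 (not isolated)
Conditions: HC≡CMgBr (1.1 equiv), THF, 0 °C; then 3 (1.3 equiv), DMAP (cat.), 0 °C to rt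
Reagents that add atoms: ethynylmagnesium bromide, C#C[Mg]Br
Why: Grignard 1,2-addition to the aldehyde followed by DMAP-catalysed O-acylation of the alkoxide in the same flask, with the carbinol centre formed racemic on purpose because step 3 turns it into an sp2 carbon.

Step 3
Reactants: 5 rac-1-[3,4,5-tris(benzyloxy)phenyl]prop-2-yn-1-yl 4-(benzyloxy)benzoate
Product: 7 (Z)-3-oxo-1-[3,4,5-tris(benzyloxy)phenyl]prop-1-en-2-yl 4-(benzyloxy)benzoate, via gold vinylcarbene 6 (not isolated)
Conditions: (IPr)AuNTf2 (5 mol %; IPr = 1,3-bis(2,6-diisopropylphenyl)imidazol-2-ylidene), Ph2SO (2 equiv), CH2Cl2, rt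
Reagents that add atoms: diphenyl sulfoxide, O=S(c1ccccc1)c1ccccc1
Why: Known oxidative rearrangement of terminal propargylic esters under cationic monovalent gold, in which 5-exo-dig attack of the ester carbonyl on the activated alkyne and ring opening (1,2-acyloxy migration) give vinylcarbene 6, the sulfoxide transfers its oxygen to the carbene carbon, the terminal alkyne favours the 1,2- over the 1,3-shift, and the (Z)-alkene with aryl trans to CHO is the less strained one.

Step 4
Reactants: 7 (Z)-3-oxo-1-[3,4,5-tris(benzyloxy)phenyl]prop-1-en-2-yl 4-(benzyloxy)benzoate; 8 3,5-bis(benzyloxy)phenol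
Product: 11 (2R)-5,7-bis(benzyloxy)-2-[3,4,5-tris(benzyloxy)phenyl]-2H-chromen-3-yl 4-(benzyloxy)benzoate, via ortho-hydroxyalkylation carbinol 9 (not isolated), via vinylogous o-quinone methide 10 (not isolated)
Conditions: chiral 3,3'-bis(2,4,6-triisopropylphenyl)-1,1'-binaphthyl-2,2'-diyl N-triflylphosphoramide (10 mol %) of the sense that gives (2R)-11, 8 (1.2 equiv), 5 Å MS, toluene, −20 °C
Reagents that add atoms: none
Why: Proposed new method: the bifunctional chiral acid binds the phenol O–H of 8 (at P=O) and the aldehyde oxygen of 7 (at N–H), so the ortho carbon of 8 adds 1,2 to the formyl group (Friedel–Crafts hydroxyalkylation, C4–C4a bond), carbinol 9, activated by three ring-A oxygens, loses water to the vinylogous o-quinone methide 10 (ring A dearomatised for a moment), and 10, held by the catalyst as a hydrogen-bonded contact ion pair, closes to 11 with rearomatisation of ring A (O1–C2 bond). The closest known reaction types are the formal [3+3] chromene annulation of resorcinols and phloroglucinols with enals (Knoevenagel-type condensation then oxa-6π electrocyclisation, run racemic with ammonium salts or arylboronic acids) and the chiral N-triflylphosphoramide-catalysed cyclisation of 2-(3-hydroxyalk-1-enyl)phenols to enantioenriched 2H-chromenes through contact ion pairs; new are their merger into an intermolecular enantioselective process and the α-acyloxy enal as partner. Ring C, the only ring closed, forms by disrotatory oxa-6π electrocyclisation of the 1-oxatriene O1=C8a–C4a=C4–C3=C2, which in the protonated limit is a 6-endo-trig capture of the ring-B-stabilised allyl-cation terminus C2 by O1. The single new stereocentre C2 is controlled by the catalyst, whose anion stays bound at O1 while its 2,4,6-triisopropylphenyl walls shield one face of C2, and the (Z)-alkene keeps ring B on the outside of the closing triene so that only one rotation mode competes. The step needs 1,2- over 1,4-addition, ortho- over para-attack and a single annulation: the α-acyloxy group makes the β-carbon of 7 an electron-rich, hindered, donor-aryl-substituted enol-ester carbon that is mismatched for conjugate addition, the only free OH of 8 steers the catalyst to the two symmetry-equivalent ortho carbons and only an ortho adduct can cyclise while a para adduct reverts, and the benzyl caps leave no second OH for another annulation. The inductively withdrawing acyloxy group on the central carbon of the allyl cation, the low temperature and the sieves should keep 11 from re-ionising, so the C2 configuration should not wash out.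

Step 5
Reactants: 11 (2R)-5,7-bis(benzyloxy)-2-[3,4,5-tris(benzyloxy)phenyl]-2H-chromen-3-yl 4-(benzyloxy)benzoate
Product: 12 (2R,3R)-5,7-bis(benzyloxy)-2-[3,4,5-tris(benzyloxy)phenyl]chroman-3-yl 4-(benzyloxy)benzoate
Conditions: H2 (30 bar), [Rh(nbd)(dppb)]BF4 (5 mol %), CH2Cl2, rt
Reagents that add atoms: none
Why: Chelation-assisted homogeneous hydrogenation of an enol ester on a cationic rhodium diphosphine catalyst (alkene and ester carbonyl bind the metal as in enamide hydrogenation) leaves benzyl ethers and the C2–O1 bond alone, and because allylic strain with the C3 acyloxy group forces the C2 aryl group pseudoaxial and blocks one face of C3=C4, both hydrogens should arrive on the face that carries C2–H and set C3 as (R), cis to C2.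

Step 6
Reactants: 12 (2R,3R)-5,7-bis(benzyloxy)-2-[3,4,5-tris(benzyloxy)phenyl]chroman-3-yl 4-(benzyloxy)benzoate
Product: 13 epigallocatechin 3-O-(4-hydroxybenzoate), (2R,3R)
Conditions: H2 (1 atm), Pd(OH)2/C, THF/MeOH, rt
Reagents that add atoms: none
Why: Hydrogenolysis of six benzyl aryl ethers under neutral conditions is the standard end game for benzyl-protected flavan-3-ol esters, and the ester, the C2–O1 bond and both stereocentres should stay untouched at 1 atm and room temperature.

**Compound list**
1 | 3,4,5-trihydroxybenzaldehyde | O=Cc1cc(O)c(O)c(O)c1 | starting material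
2 | 3,4,5-tris(benzyloxy)benzaldehyde | O=Cc1cc(OCc2ccccc2)c(OCc2ccccc2)c(OCc2ccccc2)c1 | intermediate
3 | 4-(benzyloxy)benzoyl chloride | O=C(Cl)c1ccc(OCc2ccccc2)cc1 | starting material
4 | bromomagnesium 1-[3,4,5-tris(benzyloxy)phenyl]prop-2-yn-1-olate (racemic, not isolated) | C#CC(O[Mg]Br)c1cc(OCc2ccccc2)c(OCc2ccccc2)c(OCc2ccccc2)c1 | intermediate
5 | rac-1-[3,4,5-tris(benzyloxy)phenyl]prop-2-yn-1-yl 4-(benzyloxy)benzoate | C#CC(OC(=O)c1ccc(OCc2ccccc2)cc1)c1cc(OCc2ccccc2)c(OCc2ccccc2)c(OCc2ccccc2)c1 | intermediate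
6 | (IPr)gold vinylcarbene triflimide, carbene carbon trans to ring B (not isolated) | CC(C)c1cccc(C(C)C)c1N1C=C[N+](c2c(C(C)C)cccc2C(C)C)=C1[Au]=C/C(OC(=O)c1ccc(OCc2ccccc2)cc1)=C/c1cc(OCc2ccccc2)c(OCc2ccccc2)c(OCc2ccccc2)c1.O=S(=O)([N-]S(=O)(=O)C(F)(F)F)C(F)(F)F | intermediate
7 | (Z)-3-oxo-1-[3,4,5-tris(benzyloxy)phenyl]prop-1-en-2-yl 4-(benzyloxy)benzoate | O=C/C(OC(=O)c1ccc(OCc2ccccc2)cc1)=C/c1cc(OCc2ccccc2)c(OCc2ccccc2)c(OCc2ccccc2)c1 | intermediate
8 | 3,5-bis(benzyloxy)phenol | Oc1cc(OCc2ccccc2)cc(OCc2ccccc2)c1 | starting material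
9 | (Z)-3-[2,4-bis(benzyloxy)-6-hydroxyphenyl]-3-hydroxy-1-[3,4,5-tris(benzyloxy)phenyl]prop-1-en-2-yl 4-(benzyloxy)benzoate, carbinol centre undefined (not isolated) | OC(c1c(O)cc(OCc2ccccc2)cc1OCc1ccccc1)/C(OC(=O)c1ccc(OCc2ccccc2)cc1)=C/c1cc(OCc2ccccc2)c(OCc2ccccc2)c(OCc2ccccc2)c1 | intermediate
10 | 3,5-bis(benzyloxy)-6-{(Z)-2-[4-(benzyloxy)benzoyloxy]-3-[3,4,5-tris(benzyloxy)phenyl]prop-2-enylidene}cyclohexa-2,4-dien-1-one, side chain syn to the ring carbonyl (not isolated) | O=C1C=C(OCc2ccccc2)C=C(OCc2ccccc2)/C1=C/C(OC(=O)c1ccc(OCc2ccccc2)cc1)=C/c1cc(OCc2ccccc2)c(OCc2ccccc2)c(OCc2ccccc2)c1 | intermediate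
11 | (2R)-5,7-bis(benzyloxy)-2-[3,4,5-tris(benzyloxy)phenyl]-2H-chromen-3-yl 4-(benzyloxy)benzoate | O=C(OC1=Cc2c(OCc3ccccc3)cc(OCc3ccccc3)cc2O[C@@H]1c1cc(OCc2ccccc2)c(OCc2ccccc2)c(OCc2ccccc2)c1)c1ccc(OCc2ccccc2)cc1 | intermediate
12 | (2R,3R)-5,7-bis(benzyloxy)-2-[3,4,5-tris(benzyloxy)phenyl]chroman-3-yl 4-(benzyloxy)benzoate | O=C(O[C@@H]1Cc2c(OCc3ccccc3)cc(OCc3ccccc3)cc2O[C@@H]1c1cc(OCc2ccccc2)c(OCc2ccccc2)c(OCc2ccccc2)c1)c1ccc(OCc2ccccc2)cc1 | intermediate
13 | epigallocatechin 3-O-(4-hydroxybenzoate), (2R,3R) | O=C(O[C@@H]1Cc2c(O)cc(O)cc2O[C@@H]1c1cc(O)c(O)c(O)c1)c1ccc(O)cc1 | target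

**Total steps:** 6. **Longest linear sequence:** 6 steps (1 → 2 → 5 → 7 → 11 → 12 → 13).

**Steps most likely to fail**

1. **Step 4 (proposed new method).**
   - What may go wrong: conjugate Friedel–Crafts addition may outrun 1,2-addition. Facial discrimination in the ring closure may be poor. The acid may re-ionise the product, causing racemisation or hydride transfer between chromene and cation.
   - Fallback: it sets out from 7 and 8 and comes back at 11, using known chemistry. 7 and 8 are heated with PhB(OH)2 (1 equiv) and catalytic propionic acid in toluene with azeotropic removal of water. The boron-templated, ortho-specific hydroxyalkylation should give the 2-phenyl-4H-1,3,2-benzodioxaborin F1. F1 cycloreverts in the same flask to o-quinone methide 10, which closes to the racemic chromene F2.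
   - Resolution: preparative chromatography on a polysaccharide chiral stationary phase separates 11 from the (2S)-chromene F3. F3 is racemised by UV irradiation (reversible photochromic ring opening to 10 and thermal reclosure) and recycled.

2. **Step 3.**
   - What may go wrong: the cationic gold may ionise the electron-rich benzylic C–O bond. A 1,3-acyloxy shift to an allenyl ester may compete. The carbene may be consumed before oxygen transfer.
   - Fallback: it sets out from 2 and comes back at 7. Horner–Wadsworth–Emmons olefination of 2 with methyl 2-[(tert-butyldimethylsilyl)oxy]-2-(dimethoxyphosphoryl)acetate (LiN(SiMe3)2, THF, −78 °C to rt) should give methyl (Z)-2-[(tert-butyldimethylsilyl)oxy]-3-[3,4,5-tris(benzyloxy)phenyl]acrylate F4. Reduction with i-Bu2AlH (CH2Cl2, −78 °C) gives the (Z)-2-silyloxy allylic alcohol F5. MnO2 (CH2Cl2, rt) oxidises it to the (Z)-2-silyloxy enal F6. Fluoride-triggered O-acylation of this silyl enol ether with 3 (CsF, MeCN, 0 °C) exchanges silyl for the aroyl group and delivers 7.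

3. **Step 5.**
   - What may go wrong: hydrogen uptake at the hindered trisubstituted alkene may be slow. The alkene may migrate into the C2=C3 position with loss of the C2 centre. The allylic-benzylic C2–O1 bond may be cleaved reductively. The facial bias may be insufficient.
   - Fallback: it sets out from 11 and comes back at 12. MeLi (2 equiv, THF, −78 °C) cleaves the enol ester to the regiodefined C3=C4 lithium enolate F7, which leaves C2 untouched. A quench with AcOH at −78 °C gives the (2R)-flavan-3-one F8. LiBH(s-Bu)3 (L-Selectride, THF, −78 °C) attacks the ketone from the face opposite the C2 aryl group and should give the (2R,3R)-cis-flavan-3-ol F9. Acylation with 3 (Et3N, DMAP, CH2Cl2) gives 12.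

**Further compounds**
F1 | step 4 | 5,7-bis(benzyloxy)-2-phenyl-4H-1,3,2-benzodioxaborin bearing the (Z)-1-[4-(benzyloxy)benzoyloxy]-2-[3,4,5-tris(benzyloxy)phenyl]vinyl group at C4 (racemic) | B1(c2ccccc2)Oc2cc(OCc3ccccc3)cc(OCc3ccccc3)c2C(O1)/C(OC(=O)c1ccc(OCc2ccccc2)cc1)=C/c1cc(OCc2ccccc2)c(OCc2ccccc2)c(OCc2ccccc2)c1
F2 | step 4 | rac-5,7-bis(benzyloxy)-2-[3,4,5-tris(benzyloxy)phenyl]-2H-chromen-3-yl 4-(benzyloxy)benzoate | O=C(OC1=Cc2c(OCc3ccccc3)cc(OCc3ccccc3)cc2OC1c1cc(OCc2ccccc2)c(OCc2ccccc2)c(OCc2ccccc2)c1)c1ccc(OCc2ccccc2)cc1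
F3 | step 4 | (2S)-5,7-bis(benzyloxy)-2-[3,4,5-tris(benzyloxy)phenyl]-2H-chromen-3-yl 4-(benzyloxy)benzoate | O=C(OC1=Cc2c(OCc3ccccc3)cc(OCc3ccccc3)cc2O[C@H]1c1cc(OCc2ccccc2)c(OCc2ccccc2)c(OCc2ccccc2)c1)c1ccc(OCc2ccccc2)cc1
F4 | step 3 | methyl (Z)-2-[(tert-butyldimethylsilyl)oxy]-3-[3,4,5-tris(benzyloxy)phenyl]acrylate | COC(=O)/C(O[Si](C)(C)C(C)(C)C)=C/c1cc(OCc2ccccc2)c(OCc2ccccc2)c(OCc2ccccc2)c1
F5 | step 3 | (Z)-2-[(tert-butyldimethylsilyl)oxy]-3-[3,4,5-tris(benzyloxy)phenyl]prop-2-en-1-ol | OC/C(O[Si](C)(C)C(C)(C)C)=C/c1cc(OCc2ccccc2)c(OCc2ccccc2)c(OCc2ccccc2)c1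
F6 | step 3 | (Z)-2-[(tert-butyldimethylsilyl)oxy]-3-[3,4,5-tris(benzyloxy)phenyl]acrylaldehyde | O=C/C(O[Si](C)(C)C(C)(C)C)=C/c1cc(OCc2ccccc2)c(OCc2ccccc2)c(OCc2ccccc2)c1
F7 | step 5 | lithium (2R)-5,7-bis(benzyloxy)-2-[3,4,5-tris(benzyloxy)phenyl]-2H-chromen-3-olate | [Li]OC1=Cc2c(OCc3ccccc3)cc(OCc3ccccc3)cc2O[C@@H]1c1cc(OCc2ccccc2)c(OCc2ccccc2)c(OCc2ccccc2)c1
F8 | step 5 | (2R)-5,7-bis(benzyloxy)-2-[3,4,5-tris(benzyloxy)phenyl]chroman-3-one | O=C1Cc2c(OCc3ccccc3)cc(OCc3ccccc3)cc2O[C@@H]1c1cc(OCc2ccccc2)c(OCc2ccccc2)c(OCc2ccccc2)c1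
F9 | step 5 | (2R,3R)-5,7-bis(benzyloxy)-2-[3,4,5-tris(benzyloxy)phenyl]chroman-3-ol | O[C@@H]1Cc2c(OCc3ccccc3)cc(OCc3ccccc3)cc2O[C@@H]1c1cc(OCc2ccccc2)c(OCc2ccccc2)c(OCc2ccccc2)c1
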